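**Plan**

- Ring numbering: C1 (aroyl-bearing), C2H2, C3H=C4 (C4 carries the 4-methylpent-3-enyl chain), C5H2, C6 (phenyl-bearing). The enabling feature is the C5–C6 bond, which joins benzylic C6 to the allylic end of the C3=C4 alkene; a cyclobutane C1–C2–C3–C6 with a C4=C5 alkenyl group on C3 forms exactly this bond in a 1,3-shift.
- Retrosynthesis: cut C5–C6 (reclosing C3–C6 gives the vinylcyclobutane), then the C4=C5 methylene (Wittig), then the chain bond between the carbons α and β to C4 (enolate prenylation of a C3 acetyl group made by Wacker oxidation of a vinyl group), and last C1–C2 and C3–C6 of the four-membered ring ([2+2] of cardamonin and buta-1,3-diene).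
- Forward: the cyclobutane arises first by photocycloaddition; after silylation of both phenols the dienyl side chain is built on the vinyl handle; the cyclohexene arises last by ring expansion; desilylation ends the route.
- Buta-1,3-diene, not the C10 diene myrcene, is the photopartner: its two alkenes are identical, so the adduct has one constitution, whereas a 2-substituted diene is expected to be attacked largely at its 1,1-disubstituted alkene, which would end in the 3-substituted cyclohexene.
- Stereochemistry: C1 and C6 are set (trans, absolute) by the chiral Sc(OTf)3–PyBox catalyst in the photocycloaddition; C1 is carried untouched to the target, C6 is broken and re-formed trans to C1 in the ring expansion, and C3 is irrelevant because it ends sp2.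

Key step: step 6

Assumption: the (S,S) antipode of t-Bu-PyBox is taken to deliver the (1R,2R) photoadduct; if the sense of induction is the opposite, the equally available (R,R) ligand is used with no other change.

Step 1
Reactants: 1 cardamonin; 2 buta-1,3-diene
Product: 3 (2,4-dihydroxy-6-methoxyphenyl)[(1R,2R,3R)-3-ethenyl-2-phenylcyclobutyl]methanone
Conditions: Sc(OTf)3 (10 mol%), (S,S)-t-Bu-PyBox (15 mol%), Ru(bpy)3(PF6)2 (2.5 mol%), diene (10 equiv), i-PrOAc/MeCN 3:1, blue LEDs, rt, sealed tube
Reagents that add atoms: none
Why: Enantioselective Lewis acid-catalysed, triplet-sensitised [2+2] photocycloaddition of a 2′-hydroxychalcone with a 1,3-diene, in which only the chalcone chelated to the chiral scandium complex through its 2′-hydroxyl and carbonyl is sensitised by Ru(bpy)3(PF6)2, its α-carbon C1 adds to a terminal CH2 of the symmetrical diene to give a benzyl/allyl 1,4-diradical that closes C6–C3, and the ligand shields one enone face so that C1 and C6 form R,R and trans with the vinyl group at C3 settling trans to phenyl.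

Step 2
Reactants: 3 (2,4-dihydroxy-6-methoxyphenyl)[(1R,2R,3R)-3-ethenyl-2-phenylcyclobutyl]methanone
Product: 4 [2,4-bis(tert-butyldimethylsilyloxy)-6-methoxyphenyl][(1R,2R,3R)-3-ethenyl-2-phenylcyclobutyl]methanone
Conditions: TBSOTf (2.5 equiv), 2,6-lutidine (4 equiv), CH2Cl2, 0 °C to rt
Reagents that add atoms: tert-butyldimethylsilyl trifluoromethanesulfonate (TBSOTf), CC(C)(C)[Si](C)(C)OS(=O)(=O)C(F)(F)F
Why: Silyl ether formation with a silyl triflate and a hindered pyridine base should convert both phenols, including the hydrogen-bonded 2′-hydroxyl, into silyl ethers that withstand the later enolate and ylide steps, while the non-nucleophilic base leaves the C1 centre next to the shielded ketone untouched.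

Step 3
Reactants: 4 [2,4-bis(tert-butyldimethylsilyloxy)-6-methoxyphenyl][(1R,2R,3R)-3-ethenyl-2-phenylcyclobutyl]methanone
Product: 5 [2,4-bis(tert-butyldimethylsilyloxy)-6-methoxyphenyl][(1R,2R,3S)-3-acetyl-2-phenylcyclobutyl]methanone
Conditions: PdCl2 (10 mol%), Cu(OAc)2 (20 mol%), O2 (1 atm), DMA/H2O 7:1, rt
Reagents that add atoms: water, O
Why: Tsuji–Wacker oxidation, in which Markovnikov hydroxypalladation of the terminal vinyl group and β-hydride elimination give the methyl ketone while copper and oxygen return zerovalent palladium to divalent palladium, and the acetate-buffered medium should spare the aryl silyl ethers and the ring stereocentres.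

Step 4
Reactants: 5 [2,4-bis(tert-butyldimethylsilyloxy)-6-methoxyphenyl][(1R,2R,3S)-3-acetyl-2-phenylcyclobutyl]methanone
Product: 7 [2,4-bis(tert-butyldimethylsilyloxy)-6-methoxyphenyl][(1R,2R,3S)-3-(5-methylhex-4-enoyl)-2-phenylcyclobutyl]methanone, via lithium enolate 6 (not isolated)
Conditions: LiN(i-Pr)2 (1.1 equiv), THF, −78 °C; then prenyl bromide (1.5 equiv), DMPU, −78 to −20 °C
Reagents that add atoms: 1-bromo-3-methylbut-2-ene (prenyl bromide), CC(C)=CCBr
Why: Kinetic enolate alkylation, in which the amide base removes a proton from the unhindered methyl group and not from the ring methines, the doubly ortho-substituted aryl ketone is too shielded to enolise, and SN2 attack of the enolate on the allylic bromide installs the 5-methylhex-4-enoyl chain without creating a stereocentre.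

Step 5
Reactants: 7 [2,4-bis(tert-butyldimethylsilyloxy)-6-methoxyphenyl][(1R,2R,3S)-3-(5-methylhex-4-enoyl)-2-phenylcyclobutyl]methanone
Product: 8 [2,4-bis(tert-butyldimethylsilyloxy)-6-methoxyphenyl][(1R,2R,3S)-3-(6-methylhepta-1,5-dien-2-yl)-2-phenylcyclobutyl]methanone
Conditions: Ph3PCH3Br (3.0 equiv), n-BuLi (2.8 equiv), THF, 0 °C; then 7, 0 °C to rt
Reagents that add atoms: methyltriphenylphosphonium bromide, C[P+](c1ccccc1)(c1ccccc1)c1ccccc1.[Br-]
Why: Wittig methylenation, in which the unstabilised ylide converts the dialkyl ketone into the 1,1-disubstituted alkene while the far more hindered and electron-rich aryl ketone is left alone, and no stereocentre is formed.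

Step 6
Reactants: 8 [2,4-bis(tert-butyldimethylsilyloxy)-6-methoxyphenyl][(1R,2R,3S)-3-(6-methylhepta-1,5-dien-2-yl)-2-phenylcyclobutyl]methanone
Product: 9 [2,4-bis(tert-butyldimethylsilyloxy)-6-methoxyphenyl][(1R,6R)-4-(4-methylpent-3-en-1-yl)-6-phenylcyclohex-3-en-1-yl]methanone
Conditions: degassed mesitylene (0.01 M), sealed tube, 160 °C
Reagents that add atoms: none
Why: Thermal vinylcyclobutane-to-cyclohexene [1,3] rearrangement: heating homolyses the weakest ring bond, C3–C6, which is both allylic and benzylic, to a 1,4-diradical made of the C3–C4–C5 allyl radical and the C6 benzyl radical, the closest precedent being the thermal ring expansion of trans-1,2-dialkenyl- and 2-aryl-1-alkenylcyclobutanes. Recombination of C6 with the distal allyl terminus C5 closes the six-membered ring C1–C2–C3–C4–C5–C6 (ring expansion from four to six atoms by radical–radical coupling at the end of the allyl unit) and releases the cyclobutane strain. C1 takes no part and keeps its R configuration from step 1, while C3 becomes sp2, so any C3 epimer of 8 converges on the same product. The only new stereocentre, C6, is re-formed from a planar benzyl radical under control of the neighbouring C1 centre and should close trans to the bulky aroyl group through a half-chair transition state with both substituents pseudo-equatorial. The step needs bond selectivity, secured by the double benzyl/allyl stabilisation of C3–C6 cleavage over C1–C6 cleavage, and it must outrun cycloreversion of the diradical to the silylated chalcone and myrcene, which is why it is run dilute at the lowest effective temperature so that the fragments cannot recombine in a racemic Diels–Alder reaction. Any cis isomer is a diastereomer and is removed by chromatography, not by base, since epimerising its C1 centre would give the antipode of 9.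

Step 7
Reactants: 9 [2,4-bis(tert-butyldimethylsilyloxy)-6-methoxyphenyl][(1R,6R)-4-(4-methylpent-3-en-1-yl)-6-phenylcyclohex-3-en-1-yl]methanone
Product: 10 (2,4-dihydroxy-6-methoxyphenyl)[(1R,6R)-4-(4-methylpent-3-en-1-yl)-6-phenylcyclohex-3-en-1-yl]methanone
Conditions: TBAF (2.5 equiv), AcOH (2.5 equiv), THF, 0 °C
Reagents that add atoms: none
Why: Fluoride-mediated cleavage of the two aryl silyl ethers, driven by the strong Si–F bond and buffered with acetic acid so that the liberated phenoxides cannot epimerise C1, should release the target without touching either alkene.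

**Compound list**

1 | cardamonin, (E)-1-(2,4-dihydroxy-6-methoxyphenyl)-3-phenylprop-2-en-1-one | COc1cc(O)cc(O)c1C(=O)/C=C/c1ccccc1 | starting material
2 | buta-1,3-diene | C=CC=C | starting material
3 | (2,4-dihydroxy-6-methoxyphenyl)[(1R,2R,3R)-3-ethenyl-2-phenylcyclobutyl]methanone (aroyl/phenyl trans, phenyl/vinyl trans) | COc1cc(O)cc(O)c1C(=O)[C@@H]1C[C@H](C=C)[C@H]1c1ccccc1 | intermediate
4 | [2,4-bis(tert-butyldimethylsilyloxy)-6-methoxyphenyl][(1R,2R,3R)-3-ethenyl-2-phenylcyclobutyl]methanone | COc1cc(O[Si](C)(C)C(C)(C)C)cc(O[Si](C)(C)C(C)(C)C)c1C(=O)[C@@H]1C[C@H](C=C)[C@H]1c1ccccc1 | intermediate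
5 | [2,4-bis(tert-butyldimethylsilyloxy)-6-methoxyphenyl][(1R,2R,3S)-3-acetyl-2-phenylcyclobutyl]methanone | COc1cc(O[Si](C)(C)C(C)(C)C)cc(O[Si](C)(C)C(C)(C)C)c1C(=O)[C@@H]1C[C@H](C(C)=O)[C@H]1c1ccccc1 | intermediate
6 | lithium enolate of 5 (CH2=C(OLi) group on the cyclobutane carbon next to the phenyl-bearing one) | COc1cc(O[Si](C)(C)C(C)(C)C)cc(O[Si](C)(C)C(C)(C)C)c1C(=O)[C@@H]1C[C@H](C(=C)O[Li])[C@H]1c1ccccc1 | intermediate
7 | [2,4-bis(tert-butyldimethylsilyloxy)-6-methoxyphenyl][(1R,2R,3S)-3-(5-methylhex-4-enoyl)-2-phenylcyclobutyl]methanone | COc1cc(O[Si](C)(C)C(C)(C)C)cc(O[Si](C)(C)C(C)(C)C)c1C(=O)[C@@H]1C[C@H](C(=O)CCC=C(C)C)[C@H]1c1ccccc1 | intermediate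
8 | [2,4-bis(tert-butyldimethylsilyloxy)-6-methoxyphenyl][(1R,2R,3S)-3-(6-methylhepta-1,5-dien-2-yl)-2-phenylcyclobutyl]methanone | COc1cc(O[Si](C)(C)C(C)(C)C)cc(O[Si](C)(C)C(C)(C)C)c1C(=O)[C@@H]1C[C@H](C(=C)CCC=C(C)C)[C@H]1c1ccccc1 | intermediate
9 | [2,4-bis(tert-butyldimethylsilyloxy)-6-methoxyphenyl][(1R,6R)-4-(4-methylpent-3-en-1-yl)-6-phenylcyclohex-3-en-1-yl]methanone | COc1cc(O[Si](C)(C)C(C)(C)C)cc(O[Si](C)(C)C(C)(C)C)c1C(=O)[C@@H]1CC=C(CCC=C(C)C)C[C@H]1c1ccccc1 | intermediate
10 | (2,4-dihydroxy-6-methoxyphenyl)[(1R,6R)-4-(4-methylpent-3-en-1-yl)-6-phenylcyclohex-3-en-1-yl]methanone | COc1cc(O)cc(O)c1C(=O)[C@@H]1CC=C(CCC=C(C)C)C[C@H]1c1ccccc1 | target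

Total step count: 7. Longest linear sequence: 7 steps (1 to 10).

**Steps most likely to fail**

Step 6. The benzyl/allyl diradical may fragment by cycloreversion faster than it recloses at C5, and ring closure may show incomplete trans selectivity at C6. The fallback closes the cyclohexene by an enantioselective Diels–Alder reaction; it sets out from 1 and comes back to the route at 10. Selective acetylation of the non-chelated 4′-hydroxyl of 1 (Ac2O, pyridine, 0 °C) would give 4′-O-acetylcardamonin F1. Its 2′-hydroxyl and carbonyl would bind a chiral borate made from B(OPh)3 and an enantiopure 3,3′-disubstituted 1,1′-bi-2-naphthol (antipode chosen for the 1R,6R adduct; THF, 4 Å molecular sieves, rt). Cycloaddition with commercial myrcene, with the para orientation usual for a 2-substituted diene and the trans relationship fixed by the E alkene, should give the 4′-O-acetyl cyclohexene F2. Methanolysis (K2CO3, MeOH, rt) would then give 10.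

Step 1. Enantiofacial discrimination may be eroded, because the 6′-methoxy group beside the carbonyl offers the Lewis acid a second chelation mode and the free 4′-hydroxyl a second binding site; closure of the diradical at the far allyl terminus may also compete. The fallback is resolution of the racemate; it sets out from 1 and 2 and comes back at 4. The cycloaddition would be run with Sc(OTf)3 without chiral ligand (same sensitiser and light) to give 3 together with its mirror image ent-3 F3. Silylation as in step 2 would give 4 together with ent-4 F4, and preparative chromatography on a chiral stationary phase would deliver enantiopure 4.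

Step 4. Proton transfer between enolate 6 and the product may cause over-alkylation or alkylation at the ring carbon, and the enolate may add reversibly to the neighbouring aryl ketone. The fallback attaches the chain by cross-coupling; it sets out from 5 and comes back at 8, bypassing 7 and step 5. Treatment of 5 with KN(SiMe3)2 and PhNTf2 (THF, −78 °C) would give the enol triflate F5. Negishi coupling with (4-methylpent-3-en-1-yl)zinc bromide F6 (from 5-bromo-2-methylpent-2-ene, Zn and LiCl in THF) under Pd(dppf)Cl2 (THF, 50 °C) should give 8.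

**Further compounds**

F1 | step 6 | 4′-O-acetylcardamonin, 3-hydroxy-5-methoxy-4-[(E)-3-phenylprop-2-enoyl]phenyl acetate | COc1cc(OC(C)=O)cc(O)c1C(=O)/C=C/c1ccccc1
F2 | step 6 | 3-hydroxy-5-methoxy-4-{[(1R,6R)-4-(4-methylpent-3-en-1-yl)-6-phenylcyclohex-3-en-1-yl]carbonyl}phenyl acetate | COc1cc(OC(C)=O)cc(O)c1C(=O)[C@@H]1CC=C(CCC=C(C)C)C[C@H]1c1ccccc1
F3 | step 1 | ent-3, (2,4-dihydroxy-6-methoxyphenyl)[(1S,2S,3S)-3-ethenyl-2-phenylcyclobutyl]methanone | COc1cc(O)cc(O)c1C(=O)[C@H]1C[C@@H](C=C)[C@@H]1c1ccccc1
F4 | step 1 | ent-4, [2,4-bis(tert-butyldimethylsilyloxy)-6-methoxyphenyl][(1S,2S,3S)-3-ethenyl-2-phenylcyclobutyl]methanone | COc1cc(O[Si](C)(C)C(C)(C)C)cc(O[Si](C)(C)C(C)(C)C)c1C(=O)[C@H]1C[C@@H](C=C)[C@@H]1c1ccccc1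
F5 | step 4 | enol triflate of 5, 1-{(1S,2R,3R)-3-[2,4-bis(tert-butyldimethylsilyloxy)-6-methoxybenzoyl]-2-phenylcyclobutyl}ethenyl trifluoromethanesulfonate | COc1cc(O[Si](C)(C)C(C)(C)C)cc(O[Si](C)(C)C(C)(C)C)c1C(=O)[C@@H]1C[C@H](C(=C)OS(=O)(=O)C(F)(F)F)[C@H]1c1ccccc1
F6 | step 4 | (4-methylpent-3-en-1-yl)zinc bromide | CC(C)=CCC[Zn]Br
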